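**Remark on the chemistry.** Labdane numbering is used for every intermediate (ring A = C1–C5 and C10; C18 = 4α-methyl; C19 = carboxyl carbon on C4; C20 = methyl on C10; C17 = exocyclic methylene carbon). The target has 9β-H, so its side chain is trans to C20; by the CIP rules it is 4S,5R,6S,7S,9S,10R. Compounds 8–10 and 20–23 are drawn as the exo (α) anomer at C6, and 7–10 with the C10 configuration of the endo adduct; both centres later become sp2 carbons (C10 in step 14, C6 in step 17), so their configuration does not reach the target.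

**Retrosynthetic overview**
1. The 7α-hydroxyl is put in last by allylic oxidation; the 6β-benzoate and the free 19-acid come from a 19,6β-lactone, and ring B is closed through C6–C7 by attack of an allylsilane on a lactone-embedded oxocarbenium ion at C6.
2. Enabling feature: the C19 carboxyl on C4 and the oxygen on C6 are 1,3-syn on the β face of rings A and B, so they can be tied as a γ-lactone; C7 sits next to the C8=C17 exocyclic methylene, the signature of SE2' attack by a 2-(silylmethyl)allyl group.
3. C9 and the quaternary C10 come from a ketal Claisen rearrangement of a ring-A ketone with a (Z)-2-(silylmethyl)allylic alcohol made from geraniol; the C1 ketone is then removed.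
4. Ring A with C4 and C5 comes from an auxiliary-controlled Diels–Alder reaction of (5R)-5-menthyloxy-3-methylbutenolide with a 2-silyloxypentadiene.
5. Order of ring formation: lactone ring (from a furan), ring A (Diels–Alder), ring B (key step); the lactone is opened afterwards.

Key step: step 17

**Route**

Step 1
Reactants: 1 3-methylfuran-2-carboxylic acid
Product: 2 5-hydroxy-3-methylfuran-2(5H)-one (racemic pseudo-acid)
Conditions: O2, rose bengal (cat.), hν (visible), MeOH, 0 °C
Reagents that add atoms: dioxygen O=O
Why: Dye-sensitised [4+2] addition of singlet oxygen to the furan followed by decarboxylative fragmentation of the endoperoxide (photooxygenation of 2-furoic acids) should turn the carboxyl-bearing carbon into the lactone carbonyl, leaving the methyl α to it.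

Step 2
Reactants: 2 5-hydroxy-3-methylfuran-2(5H)-one; 3 (1R,2S,5R)-(−)-menthol
Product: 4 (5R)-5-[(1R,2S,5R)-menthyloxy]-3-methylfuran-2(5H)-one
Conditions: CSA (cat.), PhMe, reflux (Dean–Stark); crystallisation from hexane, mother liquor re-equilibrated with CSA
Reagents that add atoms: none
Why: Acid-catalysed acetalisation of the pseudo-acid hydroxyl; the acetal centre epimerises under the conditions, so the 5R epimer should be collected by crystallisation as for the parent menthyloxyfuranone, and this centre is the only source of absolute configuration.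

Step 3
Reactants: 5 pent-1-en-3-one
Product: 6 (Z)-3-(trimethylsilyloxy)penta-1,3-diene
Conditions: Me3SiOTf, Et3N, Et2O, 0 °C
Reagents that add atoms: trimethylsilyl triflate C[Si](C)(C)OS(=O)(=O)C(F)(F)F
Why: Soft enolisation of the ethyl ketone toward its CH2 group and O-silylation should give the 2-silyloxy diene, mainly as the Z enol ether (its geometry is not carried into the target).

Step 4
Reactants: 4 (5R)-5-menthyloxy-3-methylfuran-2(5H)-one; 6 (Z)-3-(trimethylsilyloxy)penta-1,3-diene
Product: 7 cycloadduct: cis-fused bicyclic 19,6-lactone (4α-methyl; 5α-H; 10β-methyl; menthyloxy on the α face of C6) bearing the C1=C2 trimethylsilyl enol ether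
Conditions: PhMe, BHT (cat.), 130 °C, sealed tube
Reagents that add atoms: none
Why: Thermal normal-demand Diels–Alder reaction in which the enol-ether β-carbon of the diene (C10) should bond to the butenolide β-carbon (C5) and the CH2 terminus to the methyl-bearing α-carbon (C4), on the face anti to the menthyloxy group, which sets the quaternary C4 and C5 in the absolute sense of the target.

Step 5
Reactants: 7 cycloadduct
Product: 8 keto pseudo-acid: 6-hydroxy-19,6-lactone with a C1 ketone
Conditions: CF3CO2H/H2O/THF, 45 °C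
Reagents that add atoms: water O
Why: Acid hydrolysis of the silyl enol ether and of the menthyl acetal; the cis aldehyde acid should close back to the cyclic γ-hydroxy lactone, and menthol is recovered.

Step 6
Reactants: 8 keto pseudo-acid
Product: 9 6-fluoro-19,6-lactone with a C1 ketone (fluorine on the α face)
Conditions: Et2NSF3 (DAST), CH2Cl2, −78 → −20 °C
Reagents that add atoms: diethylaminosulfur trifluoride CCN(CC)S(F)(F)F
Why: Deoxyfluorination of a hemiacetal-type hydroxyl (as in the synthesis of glycosyl fluorides) through the cyclic acyloxycarbenium ion, with fluoride entering from the convex face; the ketone should not react at this temperature.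

Step 7
Reactants: 9 fluoro keto lactone
Product: 10 C1 dimethyl ketal of the fluoro lactone
Conditions: HC(OMe)3, MeOH, PPTS (cat.), rt
Reagents that add atoms: trimethyl orthoformate COC(OC)OC; methanol CO
Why: Standard ketalisation with orthoformate as water scavenger; the C–F bond, deactivated toward ionisation by the lactone oxygen, should survive the mild acid.

Step 8
Reactants: 11 geraniol
Product: 12 geranyl tert-butyldiphenylsilyl ether
Conditions: TBDPSCl, imidazole, CH2Cl2, rt
Reagents that add atoms: tert-butyldiphenylsilyl chloride CC(C)(C)[Si](Cl)(c1ccccc1)c1ccccc1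
Why: Silylation of the primary allylic alcohol with a group that should last until step 20.

Step 9
Reactants: 12 geranyl silyl ether
Product: 13 6,7-epoxide of 12 (racemic at the epoxide carbon)
Conditions: mCPBA (1.05 equiv), CH2Cl2, −20 °C; aq. NaHCO3
Reagents that add atoms: 3-chloroperbenzoic acid OOC(=O)c1cccc(Cl)c1
Why: Prilezhaev epoxidation should select the more electron-rich distal trisubstituted alkene, because the 2,3-alkene is deactivated by the allylic oxygen.

Step 10
Reactants: 13 epoxide
Product: 14 (E)-6-(tert-butyldiphenylsilyloxy)-4-methylhex-4-enal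
Conditions: H5IO6, THF/H2O, 0 °C
Reagents that add atoms: none
Why: Periodic acid opens the epoxide to the diol and cleaves it (Malaprade cleavage) to the aldehyde and acetone without touching the E-alkene.

Step 11
Reactants: 14 aldehyde
Product: 15 (E)-tert-butyl[(3-methylhept-2-en-6-yn-1-yl)oxy]diphenylsilane
Conditions: dimethyl (1-diazo-2-oxopropyl)phosphonate, K2CO3, MeOH, 0 °C → rt
Reagents that add atoms: dimethyl (1-diazo-2-oxopropyl)phosphonate COP(=O)(OC)C(=[N+]=[N-])C(C)=O
Why: Seyferth–Gilbert homologation with the Ohira–Bestmann reagent converts the aldehyde into the terminal alkyne under mild base.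

Step 12
Reactants: 15 terminal alkyne
Product: 17 (E)-8-(tert-butyldiphenylsilyloxy)-6-methyloct-6-en-2-yn-1-ol, via lithium acetylide 16 (not isolated)
Conditions: n-BuLi, THF, −78 °C; (CH2O)n, → rt; aq. NH4Cl
Reagents that add atoms: formaldehyde (from paraformaldehyde) C=O
Why: Hydroxymethylation of the lithium acetylide gives the propargylic alcohol whose CH2OH carbon becomes C7.

Step 13
Reactants: 17 propargylic alcohol
Product: 19 (2Z,6E)-8-(tert-butyldiphenylsilyloxy)-6-methyl-2-[(trimethylsilyl)methyl]octa-2,6-dien-1-ol, via alkenylmagnesium chelate 18 (not isolated)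
Conditions: Me3SiCH2MgCl (3.5 equiv), CuBr·SMe2 (10 mol%), THF, 0 °C → reflux; aq. NH4Cl
Reagents that add atoms: (trimethylsilyl)methylmagnesium chloride C[Si](C)(C)C[Mg]Cl
Why: Copper-catalysed anti-carbomagnesiation of the propargylic alkoxide should deliver CH2SiMe3 to the carbon next to CH2OH and magnesium to the distal carbon in a five-membered chelate, so that after protonation the chain is cis to CH2SiMe3 and trans to CH2OH.

Step 14
Reactants: 10 dimethyl ketal; 19 allylic alcohol
Product: 21 C1 ketone with quaternary C10 (10β-methyl) bearing C9 (9β-H; C11–C15 chain) and the C8(=C7H2)–C17H2SiMe3 allylsilane, via allyl enol ether 20 (not isolated)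
Conditions: EtCO2H (10 mol%), xylenes, 140 °C, MeOH distilled off
Reagents that add atoms: none
Why: Ketal Claisen rearrangement: acid-catalysed exchange should give the more substituted C1=C10 allyl enol ether, whose [3,3] shift through a chair transition state on the face opposite the lactone bridge puts the new C10–C9 bond trans to C5–C6, while the chain, trans to the O–CH2 carbon in 19, sits pseudo-equatorial and gives the 9β-H configuration.

Step 15
Reactants: 21 ketone
Product: 22 C1 tosylhydrazone of 21
Conditions: TsNHNH2, MeOH, 60 °C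
Reagents that add atoms: 4-methylbenzenesulfonohydrazide Cc1ccc(cc1)S(=O)(=O)NN
Why: Condensation of the hydrazide with the only ketone; the neutral medium leaves the allylsilane and the C–F bond alone.

Step 16
Reactants: 22 tosylhydrazone
Product: 23 deoxygenated (C1H2) fluoro lactone carrying the allylsilane side arm
Conditions: catecholborane, CHCl3, 0 °C → rt; then NaOAc·3H2O, reflux
Reagents that add atoms: none
Why: Kabalka reduction: hydride adds to C=N, sulfinate is eliminated and the diazene loses N2, which should give the methylene group without any intermediate that could scramble C9 or C10, and uncatalysed catecholborane does not touch the alkenes.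

Step 17
Reactants: 23 fluoro lactone with allylsilane
Product: 25 19,6β-lactone of the 9βH-labda-8(17),13E-diene skeleton with the 15-silyl ether, via acyloxycarbenium triflate 24 (not isolated)
Conditions: Me3SiOTf (20 mol%), 2,6-di-tert-butyl-4-methylpyridine (30 mol%), CH2Cl2, −78 → −20 °C
Reagents that add atoms: none
Why: Silicon (first from the catalyst, then from the substrate's own Me3Si group) abstracts the exocyclic fluoride at C6, a leaving group that, unlike an alkoxy group, cannot be bypassed by opening of the lactone, and gives the cyclic acyloxycarbenium ion 24. The terminal carbon C7 of the 2-(silylmethyl)allyl unit attacks C6 anti to silicon (SE2'), the β-silyl cation collapses to the C8=C17 exocyclic methylene and Me3SiF leaves, so ring B, the C6–C7 bond and the 8(17)-alkene arise in one event from a bicyclic precursor. The closest known reactions are the intramolecular Hosomi–Sakurai reaction of 2-(silylmethyl)allyl groups with oxocarbenium ions and the C-allylation of anomeric fluorides with allylsilanes. Ring B closes in a 6-endo mode with respect to the allylsilane π bond and exo with respect to the C6=O+ bond, and the trans ring fusion follows from the diequatorial C5–C6 and C10–C9 bonds on ring A set in steps 4 and 14. The only new stereocentre, C6, is controlled by the lactone tether: O6 stays bonded to C19 on the β face and C7 can reach the planar cation only from the side of C10, which gives the 6β-oxygen. The step needs chemoselective ionisation and an intact allylsilane, secured by the strength of the Si–F bond, by the hindered base that removes triflic acid, and by the distance of the side-chain alkene, which could only close a seven- or eight-membered ring.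

Step 18
Reactants: 25 tricyclic lactone
Product: 27 6β-benzoyloxy-15-(tert-butyldiphenylsilyloxy)-9βH-labda-8(17),13E-dien-19-oic acid, via potassium hydroxy carboxylate 26 (not isolated)
Conditions: KOH (1.1 equiv), MeOH/H2O, 65 °C; evaporate, PhMe azeotrope; KHMDS (1.2 equiv), THF/DMF, −78 °C; N-benzoylimidazole (1.5 equiv), −78 → 0 °C; 1 M HCl to pH 3, 0 °C
Reagents that add atoms: potassium hydroxide [K+].[OH-]; N-benzoylimidazole O=C(c1ccccc1)n1ccnc1
Why: Saponification gives the hydroxy carboxylate, and acylation of its potassium alkoxide with an acyl imidazole, which does not activate a carboxylate, should place the benzoate on O6 without opening a path back to the lactone; the C6–O bond is never broken, so the configuration is kept.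

Step 19
Reactants: 27 benzoate acid
Product: 28 6β-benzoyloxy-7α-hydroxy-15-(tert-butyldiphenylsilyloxy)-9βH-labda-8(17),13E-dien-19-oic acid
Conditions: SeO2 (0.3 equiv), t-BuOOH (3 equiv), CH2Cl2, rt
Reagents that add atoms: selenium dioxide O=[Se]=O (oxygen donor, catalytic); tert-butyl hydroperoxide CC(C)(C)OO (terminal oxidant)
Why: Riley–Sharpless allylic oxidation: the ene reaction at the exocyclic methylene removes the axial 7α-H and the [2,3] shift of the allylseleninic acid returns oxygen to the same α face, anti to the 6β-benzoate and C20, while the side-chain alkene is deactivated by its allylic silyloxy group, as the proximal alkene is in geranyl derivatives.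

Step 20
Reactants: 28 silyl ether
Product: 29 (4S,5R,6S,7S,9S,10R)-6-benzoyloxy-7,15-dihydroxylabda-8(17),13E-dien-19-oic acid (CNP0149011.1)
Conditions: HF·pyridine, THF/pyridine, 0 °C → rt
Reagents that add atoms: none
Why: Fluoride-mediated desilylation of the primary silyl ether; the hindered benzoate cannot migrate to the trans-diaxial 7α-hydroxyl, and the acid and alkenes are inert.

**Compound list**
1 | 3-methylfuran-2-carboxylic acid | Cc1ccoc1C(=O)O | starting material
2 | 5-hydroxy-3-methylfuran-2(5H)-one (racemic) | CC1=CC(O)OC1=O | intermediate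
3 | (1R,2S,5R)-(−)-menthol | O[C@@H]1C[C@H](C)CC[C@H]1C(C)C | starting material
4 | (5R)-5-[(1R,2S,5R)-menthyloxy]-3-methylfuran-2(5H)-one | CC1=C[C@H](O[C@@H]2C[C@H](C)CC[C@H]2C(C)C)OC1=O | intermediate
5 | pent-1-en-3-one | C=CC(=O)CC | starting material
6 | (Z)-3-(trimethylsilyloxy)penta-1,3-diene | C/C=C(\O[Si](C)(C)C)C=C | intermediate
7 | Diels–Alder adduct (cis-fused 19,6-lactone, C1=C2 silyl enol ether, 6-O-menthyl) | C[C@@H]1C(O[Si](C)(C)C)=CC[C@]2(C)C(=O)O[C@@H](O[C@@H]3C[C@H](C)CC[C@H]3C(C)C)[C@H]12 | intermediate
8 | keto pseudo-acid (6-hydroxy-19,6-lactone, C1 ketone) | C[C@@H]1C(=O)CC[C@]2(C)C(=O)O[C@@H](O)[C@H]12 | intermediate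
9 | 6-fluoro-19,6-lactone, C1 ketone | C[C@@H]1C(=O)CC[C@]2(C)C(=O)O[C@@H](F)[C@H]12 | intermediate
10 | 6-fluoro-19,6-lactone, C1 dimethyl ketal | C[C@@H]1C(OC)(OC)CC[C@]2(C)C(=O)O[C@@H](F)[C@H]12 | intermediate
11 | geraniol | CC(C)=CCC/C(C)=C/CO | starting material
12 | geranyl tert-butyldiphenylsilyl ether | CC(C)=CCC/C(C)=C/CO[Si](c1ccccc1)(c1ccccc1)C(C)(C)C | intermediate
13 | 6,7-epoxygeranyl tert-butyldiphenylsilyl ether (racemic epoxide) | CC1(C)OC1CC/C(C)=C/CO[Si](c1ccccc1)(c1ccccc1)C(C)(C)C | intermediate
14 | (E)-6-(tert-butyldiphenylsilyloxy)-4-methylhex-4-enal | O=CCC/C(C)=C/CO[Si](c1ccccc1)(c1ccccc1)C(C)(C)C | intermediate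
15 | (E)-tert-butyl[(3-methylhept-2-en-6-yn-1-yl)oxy]diphenylsilane | C#CCC/C(C)=C/CO[Si](c1ccccc1)(c1ccccc1)C(C)(C)C | intermediate
16 | lithium acetylide of 15 | [Li]C#CCC/C(C)=C/CO[Si](c1ccccc1)(c1ccccc1)C(C)(C)C | intermediate (not isolated)
17 | (E)-8-(tert-butyldiphenylsilyloxy)-6-methyloct-6-en-2-yn-1-ol | OCC#CCC/C(C)=C/CO[Si](c1ccccc1)(c1ccccc1)C(C)(C)C | intermediate
18 | five-membered alkenylmagnesium alkoxide chelate | C[Si](C)(C)CC1=C(CC/C(C)=C/CO[Si](c2ccccc2)(c2ccccc2)C(C)(C)C)[Mg]OC1 | intermediate (not isolated)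
19 | (2Z,6E)-8-(tert-butyldiphenylsilyloxy)-6-methyl-2-[(trimethylsilyl)methyl]octa-2,6-dien-1-ol | OC/C(C[Si](C)(C)C)=C/CC/C(C)=C/CO[Si](c1ccccc1)(c1ccccc1)C(C)(C)C | intermediate
20 | C1=C10 allyl enol ether of the fluoro lactone | CC1=C(OC/C(C[Si](C)(C)C)=C/CC/C(C)=C/CO[Si](c3ccccc3)(c3ccccc3)C(C)(C)C)CC[C@]2(C)C(=O)O[C@@H](F)[C@H]12 | intermediate (not isolated)
21 | Claisen ketone (C1 ketone, quaternary C10, C9 stereocentre, 2-(silylmethyl)allyl arm) | C=C(C[Si](C)(C)C)[C@@H](CC/C(C)=C/CO[Si](c3ccccc3)(c3ccccc3)C(C)(C)C)[C@@]1(C)C(=O)CC[C@]2(C)C(=O)O[C@@H](F)[C@H]12 | intermediate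
22 | C1 tosylhydrazone of 21 (C=N geometry not defined) | C=C(C[Si](C)(C)C)[C@@H](CC/C(C)=C/CO[Si](c3ccccc3)(c3ccccc3)C(C)(C)C)[C@@]1(C)C(=NNS(=O)(=O)c3ccc(C)cc3)CC[C@]2(C)C(=O)O[C@@H](F)[C@H]12 | intermediate
23 | deoxygenated fluoro lactone with allylsilane arm | C=C(C[Si](C)(C)C)[C@@H](CC/C(C)=C/CO[Si](c3ccccc3)(c3ccccc3)C(C)(C)C)[C@@]1(C)CCC[C@]2(C)C(=O)O[C@@H](F)[C@H]12 | intermediate
24 | lactone acyloxycarbenium triflate | C=C(C[Si](C)(C)C)[C@@H](CC/C(C)=C/CO[Si](c3ccccc3)(c3ccccc3)C(C)(C)C)[C@@]1(C)CCC[C@]2(C)C(=O)[O+]=C[C@H]12.[O-]S(=O)(=O)C(F)(F)F | intermediate (not isolated)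
25 | 15-(tert-butyldiphenylsilyloxy)-9βH-labda-8(17),13E-dien-19,6β-olide | C=C1C[C@H]2OC(=O)[C@@]3(C)CCC[C@](C)([C@@H]1CC/C(C)=C/CO[Si](c4ccccc4)(c4ccccc4)C(C)(C)C)[C@@H]23 | intermediate
26 | potassium 6β-hydroxy-15-(tert-butyldiphenylsilyloxy)-9βH-labda-8(17),13E-dien-19-oate | C=C1[C@@H](CC/C(C)=C/CO[Si](c3ccccc3)(c3ccccc3)C(C)(C)C)[C@@]2(C)CCC[C@](C)(C(=O)[O-])[C@@H]2[C@H](O)C1.[K+] | intermediate (not isolated)
27 | 6β-benzoyloxy-15-(tert-butyldiphenylsilyloxy)-9βH-labda-8(17),13E-dien-19-oic acid | C=C1[C@@H](CC/C(C)=C/CO[Si](c3ccccc3)(c3ccccc3)C(C)(C)C)[C@@]2(C)CCC[C@](C)(C(=O)O)[C@@H]2[C@H](OC(=O)c2ccccc2)C1 | intermediate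
28 | 6β-benzoyloxy-7α-hydroxy-15-(tert-butyldiphenylsilyloxy)-9βH-labda-8(17),13E-dien-19-oic acid | C=C1[C@@H](CC/C(C)=C/CO[Si](c3ccccc3)(c3ccccc3)C(C)(C)C)[C@@]2(C)CCC[C@](C)(C(=O)O)[C@@H]2[C@H](OC(=O)c2ccccc2)[C@H]1O | intermediate
29 | CNP0149011.1, (4S,5R,6S,7S,9S,10R)-6-benzoyloxy-7,15-dihydroxylabda-8(17),13E-dien-19-oic acid | C=C1[C@@H](CC/C(C)=C/CO)[C@@]2(C)CCC[C@](C)(C(=O)O)[C@@H]2[C@H](OC(=O)c2ccccc2)[C@H]1O | target

**Step count and risks**

Total: 20 steps. Longest linear sequence: 13 steps (steps 8–13 then 14–20 from geraniol; the branch from 1, steps 1, 2, 4–7 then 14–20, is equally long).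

Steps most likely to fail:

1. Step 14 (ketal Claisen). The rearrangement may leak through the less substituted C1=C2 enol ether, delivering the allyl group to C2, or pass partly through a boat transition state and erode the C9 configuration. The fallback blocks C2 as an alkene. It sets out from 9: kinetic enolisation (LDA, Me3SiCl, THF, −78 °C) should give the C1=C2 silyl enol ether F1, and Saegusa–Ito dehydrogenation (Pd(OAc)2, MeCN, rt) the C2=C3 enone F2, whose only enolisable position is C10. Ketalisation (HC(OMe)3, MeOH, PPTS) should give the enone dimethyl ketal F3, and the same Claisen conditions with 19 can then only pass through the cross-conjugated C1=C10 dienol ether and should give the enone Claisen product F4. Conjugate reduction with [(Ph3P)CuH]6 (PhH, rt) returns to the route at 21.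

2. Step 18 (lactone opening and 6-O-benzoylation). The carboxylate may be acylated before the hindered 6β-alkoxide, and the mixed anhydride would then be captured by O6 with return to the lactone; the alkoxide may also fail to acylate. The fallback takes C19 out of the acid oxidation level for the acylation. It sets out from 25: LiAlH4 (THF, 0 °C) should give the 6β,19-diol F5, and Et3SiCl/imidazole the 19-triethylsilyl ether F6. Benzoylation (BzCl, DMAP, pyridine, 60 °C) should give the 6β-benzoate F7, and PPTS/MeOH (0 °C) the 19-alcohol F8. Oxidation with TEMPO (cat.)/PhI(OAc)2 in MeCN/H2O should convert the primary alcohol into the acid and return to the route at 27.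

3. Step 19 (allylic oxidation). The ene reaction may compete at the side-chain alkene (oxidation at C12), or the new alcohol may be over-oxidised to the 7-ketone. The fallback inverts deprotection and oxidation so that the side-chain alkene carries an electron-withdrawing allylic acetate. It sets out from 27: HF·pyridine should give the 15-alcohol F9, and Ac2O/pyridine (aqueous work-up cleaves the mixed anhydride) the 15-acetate F10. SeO2/t-BuOOH should then give the 7α-hydroxy 15-acetate F11, and K2CO3/MeOH at 0 °C, which should spare the hindered secondary benzoate, returns to the route at 29.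

**Further compounds**
F1 | step 14 | C1=C2 trimethylsilyl enol ether of 9 | C[C@@H]1C(O[Si](C)(C)C)=CC[C@]2(C)C(=O)O[C@@H](F)[C@H]12
F2 | step 14 | C2=C3 enone of the fluoro lactone | C[C@@H]1C(=O)C=C[C@]2(C)C(=O)O[C@@H](F)[C@H]12
F3 | step 14 | dimethyl ketal of enone F2 | C[C@@H]1C(OC)(OC)C=C[C@]2(C)C(=O)O[C@@H](F)[C@H]12
F4 | step 14 | Claisen product with C2=C3 enone | C=C(C[Si](C)(C)C)[C@@H](CC/C(C)=C/CO[Si](c3ccccc3)(c3ccccc3)C(C)(C)C)[C@@]1(C)C(=O)C=C[C@]2(C)C(=O)O[C@@H](F)[C@H]12
F5 | step 18 | 15-(tert-butyldiphenylsilyloxy)-9βH-labda-8(17),13E-diene-6β,19-diol | C=C1[C@@H](CC/C(C)=C/CO[Si](c3ccccc3)(c3ccccc3)C(C)(C)C)[C@@]2(C)CCC[C@](C)(CO)[C@@H]2[C@H](O)C1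
F6 | step 18 | 19-triethylsilyl ether of F5 | C=C1[C@@H](CC/C(C)=C/CO[Si](c3ccccc3)(c3ccccc3)C(C)(C)C)[C@@]2(C)CCC[C@](C)(CO[Si](CC)(CC)CC)[C@@H]2[C@H](O)C1
F7 | step 18 | 6β-benzoate of F6 | C=C1[C@@H](CC/C(C)=C/CO[Si](c3ccccc3)(c3ccccc3)C(C)(C)C)[C@@]2(C)CCC[C@](C)(CO[Si](CC)(CC)CC)[C@@H]2[C@H](OC(=O)c2ccccc2)C1
F8 | step 18 | 6β-benzoyloxy-15-(tert-butyldiphenylsilyloxy)-9βH-labda-8(17),13E-dien-19-ol | C=C1[C@@H](CC/C(C)=C/CO[Si](c3ccccc3)(c3ccccc3)C(C)(C)C)[C@@]2(C)CCC[C@](C)(CO)[C@@H]2[C@H](OC(=O)c2ccccc2)C1
F9 | step 19 | 6β-benzoyloxy-15-hydroxy-9βH-labda-8(17),13E-dien-19-oic acid | C=C1[C@@H](CC/C(C)=C/CO)[C@@]2(C)CCC[C@](C)(C(=O)O)[C@@H]2[C@H](OC(=O)c2ccccc2)C1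
F10 | step 19 | 15-acetate of F9 | C=C1[C@@H](CC/C(C)=C/COC(C)=O)[C@@]2(C)CCC[C@](C)(C(=O)O)[C@@H]2[C@H](OC(=O)c2ccccc2)C1
F11 | step 19 | 15-acetoxy-6β-benzoyloxy-7α-hydroxy-9βH-labda-8(17),13E-dien-19-oic acid | C=C1[C@@H](CC/C(C)=C/COC(C)=O)[C@@]2(C)CCC[C@](C)(C(=O)O)[C@@H]2[C@H](OC(=O)c2ccccc2)[C@H]1O
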